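**Retrosynthetic overview**
1. Target 20 ⇒ lactol 18 by O-acylation; the pyran is closed last by enol-lactolisation of a 2,10-dicarbonyl tricyclo[5.3.1.0(1,5)]undec-8-ene.
2. The bicyclo[3.2.1]octadiene of 18 ⇒ exo-cyclopropanated norbornane carbaldehyde 15 by a cationic cyclopropylcarbinyl→homoallyl one-carbon ring expansion (key step).
3. 15 ⇒ norbornenyl triflate 13 (CO supplies the formyl carbon, a sulfoxonium ylide the CH2); 13 ⇒ intramolecular Diels–Alder of a 1-alkyl-2-triflyloxycyclopentadiene with a tethered (E)-2-methyl-enoate.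
4. Diene precursor 11 ⇒ cyclopentanone + (E)-1-nitrohexa-1,5-diene (asymmetric Michael, the only source of chirality) + methyl methacrylate (cross-metathesis).
5. Ring order: cyclopentanone ring → IMDA closes cyclopentane D and the norbornene together → cyclopropane → ring expansion to the six-membered ring B → pyran C.

Assumption: in step 6 the dienophile adds to the diene face that puts CH(OMe)2 anti to the C–OTf carbon (A(1,3) control); if the other face reacts, the (R)-catalyst is used in step 2 and nothing else changes.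

**Step 1**
Reactants: 1 pent-4-enal; 2 nitromethane
Product: 4 (1E)-1-nitrohexa-1,5-diene, via nitro alcohol 3 (not isolated)
Conditions: MeNO2 (5 equiv), KOtBu (10 mol%), THF/t-BuOH, 0 °C; then MsCl, Et3N, CH2Cl2, 0 °C
Reagents that add atoms: none
Why: Henry (nitroaldol) addition followed by mesylation and E1cB elimination gives the conjugated E nitroalkene, and no stereocentre is carried forward.

**Step 2**
Reactants: 4 (1E)-1-nitrohexa-1,5-diene; 5 cyclopentanone
Product: 6 (2S)-2-[(2S)-1-nitrohex-5-en-2-yl]cyclopentan-1-one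
Conditions: 5 (5 equiv), 1-[3,5-bis(trifluoromethyl)phenyl]-3-[(2S)-pyrrolidin-2-ylmethyl]thiourea (10 mol%), PhCO2H (10 mol%), CHCl3, 0 °C; anti isomer removed by chromatography
Reagents that add atoms: none
Why: Enamine-catalysed asymmetric Michael addition of a ketone to a nitroalkene, in which the (S)-pyrrolidine enamine attacks the thiourea-bound nitroalkene through the synclinal transition state and sets the side-chain stereocentre (S), the only source of absolute configuration (the ring α-centre is erased later).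

**Step 3**
Reactants: 6 (2S)-2-[(2S)-1-nitrohex-5-en-2-yl]cyclopentan-1-one
Product: 7 2-[(2S)-1,1-dimethoxyhex-5-en-2-yl]cyclopentan-1-one
Conditions: NaOMe, MeOH, 0 °C; then added to H2SO4/MeOH, −40 °C; aq. NaHCO3
Reagents that add atoms: methanol (CO)
Why: Nef reaction run in acidic methanol converts the nitronate into the aldehyde, which is trapped as its dimethyl acetal, and the adjacent stereocentre is not enolisable and is untouched.

**Step 4**
Reactants: 7 2-[(2S)-1,1-dimethoxyhex-5-en-2-yl]cyclopentan-1-one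
Product: 9 5-[(2S)-1,1-dimethoxyhex-5-en-2-yl]cyclopent-2-en-1-one, via silyl enol ether 8 (not isolated)
Conditions: LDA, TMSCl, THF, −78 °C; then Pd(OAc)2 (1.0 equiv), MeCN, rt
Reagents that add atoms: none
Why: Saegusa–Ito dehydrogenation, in which kinetic deprotonation at the unsubstituted α-CH2, silylation and Pd(II)-mediated β-hydride elimination give the enone (the other enone regioisomer would converge on the same diene in step 6).

**Step 5**
Reactants: 9 5-[(2S)-1,1-dimethoxyhex-5-en-2-yl]cyclopent-2-en-1-one; 10 methyl methacrylate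
Product: 11 methyl (2E,6S)-7,7-dimethoxy-2-methyl-6-(2-oxocyclopent-3-en-1-yl)hept-2-enoate
Conditions: 10 (10 equiv), Hoveyda–Grubbs II (5 mol%), CH2Cl2, 40 °C
Reagents that add atoms: none
Why: Olefin cross-metathesis of a terminal alkene with a 1,1-disubstituted acrylate gives the trisubstituted E enoate, whose geometry is later translated into the quaternary ester-bearing centre.

**Step 6**
Reactants: 11 methyl (2E,6S)-7,7-dimethoxy-2-methyl-6-(2-oxocyclopent-3-en-1-yl)hept-2-enoate
Product: 13 methyl (1S,2S,5R,6R,7S)-2-(dimethoxymethyl)-6-methyl-9-(trifluoromethanesulfonyloxy)tricyclo[5.2.1.0(1,5)]dec-8-ene-6-carboxylate, via dienyl triflate 12 (not isolated)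
Conditions: KHMDS, THF, −78 °C; PhNTf2, −78 → 0 °C; then PhMe, BHT, 90 °C
Reagents that add atoms: N-phenylbis(trifluoromethanesulfonimide) (O=S(=O)(N(c1ccccc1)S(=O)(=O)C(F)(F)F)C(F)(F)F)
Why: O-triflation of the cross-conjugated dienolate gives a 1-alkyl-2-triflyloxycyclopentadiene that undergoes an intramolecular Diels–Alder reaction in which the three-atom tether forces the fused mode, the E alkene places CO2Me endo and CH3 exo, and A(1,3) strain between the side-chain stereocentre and the C–OTf bond selects the diene face, so C1, C5, C6 and C7 are set in absolute terms.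

**Step 7**
Reactants: 13 methyl (1S,2S,5R,6R,7S)-2-(dimethoxymethyl)-6-methyl-9-(trifluoromethanesulfonyloxy)tricyclo[5.2.1.0(1,5)]dec-8-ene-6-carboxylate
Product: 14 methyl (1S,2S,5R,6R,7S)-2-(dimethoxymethyl)-9-formyl-6-methyltricyclo[5.2.1.0(1,5)]dec-8-ene-6-carboxylate
Conditions: Pd(PPh3)4 (5 mol%), CO (1 atm), Bu3SnH (slow addition), LiCl, THF, 50 °C
Reagents that add atoms: carbon monoxide ([C-]#[O+])
Why: Palladium-catalysed reductive carbonylation (formylation) of an enol triflate by oxidative addition, CO insertion and hydride transfer gives the enal without touching any stereocentre.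

**Step 8**
Reactants: 14 methyl (1S,2S,5R,6R,7S)-2-(dimethoxymethyl)-9-formyl-6-methyltricyclo[5.2.1.0(1,5)]dec-8-ene-6-carboxylate
Product: 15 methyl (1S,2S,5R,6R,7S)-2-(dimethoxymethyl)-9-formyl-6-methyl-8,9-methanotricyclo[5.2.1.0(1,5)]decane-6-carboxylate (exo cyclopropane, endo CHO)
Conditions: Me3S(O)I, NaH, DMSO/THF, 0 °C → rt
Reagents that add atoms: trimethylsulfoxonium iodide (C[S+](C)(C)=O.[I-])
Why: Corey–Chaykovsky cyclopropanation, in which conjugate addition of the sulfoxonium ylide to the strained enal from the exo face and 3-exo-tet closure give the exo-fused cyclopropane (both new centres are destroyed in step 9).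

**Step 9**
Reactants: 15 methyl (1S,2S,5R,6R,7S)-2-(dimethoxymethyl)-9-formyl-6-methyl-8,9-methanotricyclo[5.2.1.0(1,5)]decane-6-carboxylate
Product: 18 lactol of the target (cis-fused 2-hydroxy-2H-pyran on the (1S,2R,5R,6R,7S)-6-methyl-6-methoxycarbonyl-tricyclo[5.3.1.0(1,5)]undec-8-ene core; anomers), via bis-enol ether 16 (not isolated), via dialdehyde 17 (not isolated)
Conditions: TMSOTf (3 equiv), i-Pr2NEt (4 equiv), CH2Cl2, −78 → 0 °C; then 0.5 M HCl, THF/H2O, 0 °C → rt
Reagents that add atoms: water (O)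
Why: Proposed new method: O-silylation of the cyclopropanecarbaldehyde gives a silyloxocarbenium ion that is a cyclopropylcarbinyl cation, the strained ring-fusion bond of the cyclopropane cleaves (release of cyclopropane and norbornane strain, secondary cation) to expand the norbornane to a bicyclo[3.2.1]octenyl homoallyl cation, which can only lose a proton from the former cyclopropane CH2 (the other neighbour is a bridgehead) to give the 1-silyloxy-diene, while the same reagent pair turns the acetal into its methyl enol ether; aqueous acid then regenerates the C2 aldehyde, whose oxocarbenium is captured by the dienol oxygen (C-attack is geometrically impossible) to close the pyran, and because only cis closure is possible C2 is reset to R under thermodynamic control; closest known reaction types are silyl-iodide/Lewis-acid homoconjugate opening of cyclopropyl ketones, iminium-activated ring opening of formylcyclopropanes, the cyclopropylcarbinyl–homoallyl rearrangement and TMSOTf/amine elimination of acetals to enol ethers.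

**Step 10**
Reactants: 18 lactol of the target; 19 3-methylbutanoyl chloride
Product: 20 CNP0315847.1 (isovalerate of lactol 18 with S acetal carbon)
Conditions: 19 (1.3 equiv), pyridine, DMAP (5 mol%), CH2Cl2, −20 → 0 °C
Reagents that add atoms: none
Why: DMAP-catalysed O-acylation of the equilibrating lactol on its less hindered convex face, trans to the cyclopentane C–C bond at the neighbouring centre, is expected to give the S acetal as in related iridoid 1-O-acyl lactols.

**Compound list**
1 | pent-4-enal | C=CCCC=O | starting material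
2 | nitromethane | C[N+](=O)[O-] | starting material
3 | 1-nitrohex-5-en-2-ol (racemic) | C=CCCC(O)C[N+](=O)[O-] | intermediate
4 | (1E)-1-nitrohexa-1,5-diene | C=CCC/C=C/[N+](=O)[O-] | intermediate
5 | cyclopentanone | O=C1CCCC1 | starting material
6 | (2S)-2-[(2S)-1-nitrohex-5-en-2-yl]cyclopentan-1-one | O=C1CCC[C@H]1[C@@H](C[N+](=O)[O-])CCC=C | intermediate
7 | 2-[(2S)-1,1-dimethoxyhex-5-en-2-yl]cyclopentan-1-one (ring α-centre inconsequential) | O=C1CCCC1[C@@H](C(OC)OC)CCC=C | intermediate
8 | trimethyl({5-[(2S)-1,1-dimethoxyhex-5-en-2-yl]cyclopent-1-en-1-yl}oxy)silane | C[Si](C)(C)OC1=CCCC1[C@@H](C(OC)OC)CCC=C | intermediate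
9 | 5-[(2S)-1,1-dimethoxyhex-5-en-2-yl]cyclopent-2-en-1-one (ring C5 inconsequential) | O=C1C=CCC1[C@@H](C(OC)OC)CCC=C | intermediate
10 | methyl methacrylate | C=C(C)C(=O)OC | starting material
11 | methyl (2E,6S)-7,7-dimethoxy-2-methyl-6-(2-oxocyclopent-3-en-1-yl)hept-2-enoate | O=C1C=CCC1[C@@H](C(OC)OC)CC/C=C(\C)C(=O)OC | intermediate
12 | methyl (2E,6S)-7,7-dimethoxy-2-methyl-6-[2-(trifluoromethanesulfonyloxy)cyclopenta-1,3-dien-1-yl]hept-2-enoate | FC(F)(F)S(=O)(=O)OC1=C([C@@H](C(OC)OC)CC/C=C(\C)C(=O)OC)CC=C1 | intermediate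
13 | methyl (1S,2S,5R,6R,7S)-2-(dimethoxymethyl)-6-methyl-9-(trifluoromethanesulfonyloxy)tricyclo[5.2.1.0(1,5)]dec-8-ene-6-carboxylate | COC(=O)[C@]1(C)[C@@H]2C=C(OS(=O)(=O)C(F)(F)F)[C@]3(C2)[C@@H](C(OC)OC)CC[C@@H]13 | intermediate
14 | methyl (1S,2S,5R,6R,7S)-2-(dimethoxymethyl)-9-formyl-6-methyltricyclo[5.2.1.0(1,5)]dec-8-ene-6-carboxylate | COC(=O)[C@]1(C)[C@@H]2C=C(C=O)[C@]3(C2)[C@@H](C(OC)OC)CC[C@@H]13 | intermediate
15 | methyl (1S,2S,5R,6R,7S)-2-(dimethoxymethyl)-9-formyl-6-methyl-8,9-methanotricyclo[5.2.1.0(1,5)]decane-6-carboxylate (exo cyclopropane, endo CHO) | COC(=O)[C@]1(C)[C@@H]2[C@H]3C[C@@]3(C=O)[C@]4(C2)[C@@H](C(OC)OC)CC[C@@H]14 | intermediate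
16 | methyl 2-(methoxymethylidene)-6-methyl-10-[(trimethylsilyloxy)methylidene]tricyclo[5.3.1.0(1,5)]undec-8-ene-6-carboxylate (core as in 15; enol ether geometries not defined) | COC(=O)[C@]1(C)[C@@H]2C=CC(=CO[Si](C)(C)C)[C@]3(C2)C(=COC)CC[C@@H]13 | intermediate
17 | methyl 2,10-diformyl-6-methyltricyclo[5.3.1.0(1,5)]undec-8-ene-6-carboxylate (C2 and C10 epimers, equilibrating) | COC(=O)[C@]1(C)[C@@H]2C=CC(C=O)[C@]3(C2)C(C=O)CC[C@@H]13 | intermediate
18 | lactol of the target: enol form of the C10 formyl group of 17 closed onto the C2 formyl group as a cis-fused 2-hydroxy-2H-pyran, core (1S,2R,5R,6R,7S), anomeric mixture | COC(=O)[C@]1(C)[C@@H]2C=CC3=COC(O)[C@@H]4CC[C@@H]1[C@]34C2 | intermediate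
19 | 3-methylbutanoyl chloride (isovaleryl chloride) | CC(C)CC(=O)Cl | starting material
20 | CNP0315847.1: 3-methylbutanoate of lactol 18, acetal carbon S, core (1S,2R,5R,6R,7S) | COC(=O)[C@]1(C)[C@@H]2C=CC3=CO[C@@H](OC(=O)CC(C)C)[C@@H]4CC[C@@H]1[C@]34C2 | target

**Totals**
Total step count: 10. Longest linear sequence: 10 steps (from pent-4-enal).

**Three steps most likely to fail**

Step 9 (the proposed new ring expansion). The cyclopropane may open at its external bond, the cation may be captured or rearrange before elimination, or the C2 reset may be incomplete. The fallback uses known chemistry, sets out from 11 and comes back at 18. Soft enolisation of 11 (TBSOTf, Et3N) gives the 2-silyloxydiene F1, which cyclises on gentle warming (intramolecular Diels–Alder) to the tricyclic silyl enol ether F2. Simmons–Smith cyclopropanation (Et2Zn, CH2I2) gives the siloxycyclopropane F3. FeCl3 in DMF then effects the oxidative one-carbon ring expansion (alkoxy-radical β-scission of the ring-fusion bond) to the β-chloro ketone F4, and NaOAc in MeOH eliminates HCl to the bicyclo[3.2.1]octenone F5. Wittig methoxymethylenation (Ph3P=CHOMe) gives the dienol methyl ether F6, and aqueous HCl/THF followed by catalytic DBU (to epimerise C2) closes lactol 18.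

Step 6 (triflyloxy-diene Diels–Alder). The electron-poor dienyl triflate may cyclise sluggishly or with poor facial selectivity. The fallback sets out from 11 and comes back at 13. LiHMDS (THF, −78 → 0 °C) lets the cross-conjugated dienolate close by two successive intramolecular Michael additions (anionic formal [4+2]) to the tricyclic ketone F7, and KHMDS/PhNTf2 then converts its only enolisable position into triflate 13.

Step 8 (ylide cyclopropanation of an enal). The ylide may instead add 1,2 to the aldehyde and give an epoxide. The fallback sets out from 14 and comes back at 15. Luche reduction (NaBH4, CeCl3) gives the allylic alcohol F8, hydroxyl-directed Simmons–Smith cyclopropanation (Et2Zn, CH2I2) on the exo face gives the cyclopropylmethanol F9, and Dess–Martin oxidation returns 15.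

**Further compounds**
F1 | step 9 | methyl (2E,6S)-6-{2-[(tert-butyldimethylsilyl)oxy]cyclopenta-1,3-dien-1-yl}-7,7-dimethoxy-2-methylhept-2-enoate | CC(C)(C)[Si](C)(C)OC1=C([C@@H](C(OC)OC)CC/C=C(\C)C(=O)OC)CC=C1
F2 | step 9 | methyl (1S,2S,5R,6R,7S)-9-[(tert-butyldimethylsilyl)oxy]-2-(dimethoxymethyl)-6-methyltricyclo[5.2.1.0(1,5)]dec-8-ene-6-carboxylate | COC(=O)[C@]1(C)[C@@H]2C=C(O[Si](C)(C)C(C)(C)C)[C@]3(C2)[C@@H](C(OC)OC)CC[C@@H]13
F3 | step 9 | methyl 9-[(tert-butyldimethylsilyl)oxy]-2-(dimethoxymethyl)-6-methyl-8,9-methanotricyclo[5.2.1.0(1,5)]decane-6-carboxylate (exo cyclopropane) | COC(=O)[C@]1(C)[C@@H]2[C@H]3C[C@@]3(O[Si](C)(C)C(C)(C)C)[C@]4(C2)[C@@H](C(OC)OC)CC[C@@H]14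
F4 | step 9 | methyl 8-chloro-2-(dimethoxymethyl)-6-methyl-10-oxotricyclo[5.3.1.0(1,5)]undecane-6-carboxylate (C8 epimers) | COC(=O)[C@]1(C)[C@@H]2C(Cl)CC(=O)[C@]3(C2)[C@@H](C(OC)OC)CC[C@@H]13
F5 | step 9 | methyl 2-(dimethoxymethyl)-6-methyl-10-oxotricyclo[5.3.1.0(1,5)]undec-8-ene-6-carboxylate | COC(=O)[C@]1(C)[C@@H]2C=CC(=O)[C@]3(C2)[C@@H](C(OC)OC)CC[C@@H]13
F6 | step 9 | methyl 2-(dimethoxymethyl)-10-(methoxymethylidene)-6-methyltricyclo[5.3.1.0(1,5)]undec-8-ene-6-carboxylate | COC(=O)[C@]1(C)[C@@H]2C=CC(=COC)[C@]3(C2)[C@@H](C(OC)OC)CC[C@@H]13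
F7 | step 6 | methyl (1S,2S,5R,6R,7S)-2-(dimethoxymethyl)-6-methyl-9-oxotricyclo[5.2.1.0(1,5)]decane-6-carboxylate | COC(=O)[C@]1(C)[C@@H]2CC(=O)[C@]3(C2)[C@@H](C(OC)OC)CC[C@@H]13
F8 | step 8 | methyl (1S,2S,5R,6R,7S)-2-(dimethoxymethyl)-9-(hydroxymethyl)-6-methyltricyclo[5.2.1.0(1,5)]dec-8-ene-6-carboxylate | COC(=O)[C@]1(C)[C@@H]2C=C(CO)[C@]3(C2)[C@@H](C(OC)OC)CC[C@@H]13
F9 | step 8 | methyl 2-(dimethoxymethyl)-9-(hydroxymethyl)-6-methyl-8,9-methanotricyclo[5.2.1.0(1,5)]decane-6-carboxylate (exo cyclopropane) | COC(=O)[C@]1(C)[C@@H]2[C@H]3C[C@@]3(CO)[C@]4(C2)[C@@H](C(OC)OC)CC[C@@H]14
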